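**Plan**

- Halimane numbering is used: ring A is C1–C5 plus C10, ring B is C5–C10, the side chain C11–C15 sits on C9, and the ester is on C4. The retrosynthesis cuts the O-acetyl group, then C13–OH (epoxide hydrolysis), C13–CH3 and C14–C15 (carboalumination, formaldehyde), C13≡C14 (alkyne homologation), C2–C3 and C4–C5 (Diels–Alder), C10–C1 (vinylation), and last C8–CH3 and C9–C11.
- Enabling feature: in ring B the methyl-bearing tertiary C8 and the quaternary C9 (methyl, C11) lie β and α to C10, the later alkene carbon. C8, C9 and C10 are therefore the β-carbon, α-carbon and carbonyl carbon of 2-methylcyclohex-2-en-1-one.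
- Forward: ring B is bought as enone 1. One pot adds methyl at C8 and allyl at C9. Enol triflation and vinylation give the C5=C10–C1=C2 diene, cycloaddition with methyl methacrylate closes ring A, and the allyl group is then grown into C11–C15.
- Stereochemistry: C8 comes from the chiral copper catalyst and C9 from anti allylation of the enolate. C5 and C4 come from diene-face and endo selectivity in the Diels–Alder step. C13 and C14 come from Sharpless epoxidation of the E allylic alcohol followed by invertive hydrolysis at C13.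

Key step: step 1

Remark: the (R,S,S) enantiomer of the binaphthol/bis(1-phenylethyl)amine phosphoramidite is assumed to give the 3R series with AlMe3, by analogy with dialkylzinc additions to cyclohexenone; if the sense is opposite, the mirror-image ligand is used.

**Route**

Step 1
Reactants: 1 2-methylcyclohex-2-en-1-one; 2 trimethylaluminium; 3 allyl iodide
Product: 6 (2S,3R)-2-allyl-2,3-dimethylcyclohexan-1-one, via aluminium enolate 4 (not isolated), via lithium aluminate 5 (not isolated)
Conditions: Cu(OTf)2 (2 mol%), O,O'-(R)-1,1'-binaphthyl-2,2'-diyl N,N-bis[(S)-1-phenylethyl]phosphoramidite (4 mol%), AlMe3, Et2O, −30 °C; then MeLi, THF, DMPU, allyl iodide, −30 °C to rt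
Reagents that add atoms: none
Why: AlMe3 reduces Cu(OTf)2 and transmetalates to a phosphoramidite-bound monovalent copper–methyl species, which π-complexes enone 1, adds at the β-carbon and reductively eliminates to form the C8–CH3 bond and release aluminium enolate 4 with its double bond fixed at C9=C10. MeLi converts 4 into the more nucleophilic aluminate 5, which is C-alkylated by allyl iodide at C9 to form C9–C11. The closest known reaction type is the copper/phosphoramidite-catalysed asymmetric conjugate addition of trialkylaluminium reagents to 2-substituted cyclohexenones with in situ enolate alkylation (three-component coupling); no ring is closed. C8 is controlled by the chiral ligand, which selects the enone face for methyl delivery. C9 is controlled by the substrate: allylic strain with the C9 methyl forces the C8 methyl pseudoaxial in the half-chair enolate, so allyl iodide enters axially from the opposite face and C11 ends trans to the C8 methyl with the two methyls cis. The step needs alkylation at C9 only, which is secured because the enolate is generated regiospecifically by the conjugate addition and is trapped without a proton source that could equilibrate it towards C5.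

Step 2
Reactants: 6 (2S,3R)-2-allyl-2,3-dimethylcyclohexan-1-one
Product: 8 (5R,6S)-6-allyl-5,6-dimethylcyclohex-1-en-1-yl trifluoromethanesulfonate, via potassium enolate 7 (not isolated)
Conditions: KN(SiMe3)2, THF, −78 °C; then PhNTf2, −78 °C to 0 °C
Reagents that add atoms: N-phenylbis(trifluoromethanesulfonimide), O=S(=O)(N(c1ccccc1)S(=O)(=O)C(F)(F)F)C(F)(F)F
Why: Enol triflate formation; deprotonation can occur only at C5 because C9 is quaternary, and O-triflation of enolate 7 fixes the C5=C10 double bond without touching either stereocentre.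

Step 3
Reactants: 8 (5R,6S)-6-allyl-5,6-dimethylcyclohex-1-en-1-yl trifluoromethanesulfonate; 9 tributyl(vinyl)stannane
Product: 10 (5R,6S)-6-allyl-5,6-dimethyl-1-vinylcyclohex-1-ene
Conditions: Pd(PPh3)4 (5 mol%), LiCl, THF, 65 °C
Reagents that add atoms: none
Why: Stille cross-coupling of an alkenyl triflate with a vinylstannane under zerovalent palladium catalysis, with LiCl assisting transmetalation, forms the C10–C1 bond and gives the C5=C10–C1=C2 diene.

Step 4
Reactants: 10 (5R,6S)-6-allyl-5,6-dimethyl-1-vinylcyclohex-1-ene; 11 methyl methacrylate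
Product: 12 methyl (1S,5S,6R,8aR)-5-allyl-1,5,6-trimethyl-1,2,3,5,6,7,8,8a-octahydronaphthalene-1-carboxylate
Conditions: methyl methacrylate (5 equiv), EtAlCl2 (0.3 equiv), toluene, −40 °C to 0 °C
Reagents that add atoms: none
Why: Lewis-acid-promoted Diels–Alder reaction in which the complexed methacrylate should bond through its CH2 terminus to the unhindered vinyl carbon C2 and through its α-carbon to C5 (ortho-type regiochemistry), approach the diene face opposite the pseudoaxial C9 methyl so that H-5 ends cis to that methyl, and keep the ester endo, which places CO2Me trans to H-5 at C4.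

Step 5
Reactants: 12 methyl (1S,5S,6R,8aR)-5-allyl-1,5,6-trimethyl-1,2,3,5,6,7,8,8a-octahydronaphthalene-1-carboxylate
Product: 14 methyl (1S,5S,6R,8aR)-5-(3-hydroxypropyl)-1,5,6-trimethyl-1,2,3,5,6,7,8,8a-octahydronaphthalene-1-carboxylate, via trialkylborane 13 (not isolated)
Conditions: 9-BBN, THF, 0 °C to rt; then 30% H2O2, aq. NaOH, 0 °C
Reagents that add atoms: hydrogen peroxide, OO
Why: Hydroboration–oxidation with the bulky 9-BBN takes the monosubstituted allyl alkene anti-Markovnikov and leaves the trisubstituted C1=C10 alkene and the hindered ester untouched.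

Step 6
Reactants: 14 methyl (1S,5S,6R,8aR)-5-(3-hydroxypropyl)-1,5,6-trimethyl-1,2,3,5,6,7,8,8a-octahydronaphthalene-1-carboxylate
Product: 15 methyl (1S,5S,6R,8aR)-1,5,6-trimethyl-5-(3-oxopropyl)-1,2,3,5,6,7,8,8a-octahydronaphthalene-1-carboxylate
Conditions: Dess–Martin periodinane, NaHCO3, CH2Cl2, 0 °C to rt
Reagents that add atoms: none
Why: Dess–Martin oxidation converts the primary alcohol into the aldehyde under buffered conditions without over-oxidation.

Step 7
Reactants: 15 methyl (1S,5S,6R,8aR)-1,5,6-trimethyl-5-(3-oxopropyl)-1,2,3,5,6,7,8,8a-octahydronaphthalene-1-carboxylate; 16 dimethyl (1-diazo-2-oxopropyl)phosphonate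
Product: 17 methyl (1S,5S,6R,8aR)-5-(but-3-yn-1-yl)-1,5,6-trimethyl-1,2,3,5,6,7,8,8a-octahydronaphthalene-1-carboxylate
Conditions: K2CO3, MeOH, 0 °C to rt
Reagents that add atoms: none
Why: The Ohira–Bestmann variant of the Seyferth–Gilbert homologation turns the aldehyde into the terminal alkyne (adding C14) in K2CO3/MeOH, where the methyl ester can only exchange degenerately with methanol.

Step 8
Reactants: 17 methyl (1S,5S,6R,8aR)-5-(but-3-yn-1-yl)-1,5,6-trimethyl-1,2,3,5,6,7,8,8a-octahydronaphthalene-1-carboxylate; 2 trimethylaluminium; 18 paraformaldehyde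
Product: 20 methyl (1S,5S,6R,8aR)-5-[(3E)-5-hydroxy-3-methylpent-3-en-1-yl]-1,5,6-trimethyl-1,2,3,5,6,7,8,8a-octahydronaphthalene-1-carboxylate, via alkenylalane 19 (not isolated)
Conditions: AlMe3 (2.5 equiv), Cp2ZrCl2 (0.25 equiv), CH2Cl2, 0 °C to rt; then (CH2O)n, THF, 0 °C to rt
Reagents that add atoms: none
Why: Negishi zirconium-catalysed carboalumination adds methyl and aluminium syn across the terminal alkyne with methyl on the internal carbon C13, and alkenylalane 19 is hydroxymethylated by formaldehyde with retention, which gives the E trisubstituted allylic alcohol.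

Step 9
Reactants: 20 methyl (1S,5S,6R,8aR)-5-[(3E)-5-hydroxy-3-methylpent-3-en-1-yl]-1,5,6-trimethyl-1,2,3,5,6,7,8,8a-octahydronaphthalene-1-carboxylate
Product: 21 methyl (1S,5S,6R,8aR)-5-{2-[(2R,3R)-3-(hydroxymethyl)-2-methyloxiran-2-yl]ethyl}-1,5,6-trimethyl-1,2,3,5,6,7,8,8a-octahydronaphthalene-1-carboxylate
Conditions: Ti(OiPr)4 (10 mol%), D-(−)-diethyl tartrate (12 mol%), t-BuOOH, 4 Å molecular sieves, CH2Cl2, −20 °C
Reagents that add atoms: tert-butyl hydroperoxide, CC(C)(C)OO
Why: Sharpless asymmetric epoxidation, in which the titanium tartrate complex binds the allylic hydroxyl and delivers oxygen to one face of the C13=C14 alkene only; D-(−)-diethyl tartrate should give the (2R,3R)-epoxide, the mirror image of the (2S,3S) series that (E)-3-methylalk-2-en-1-ols give with the L-(+) ester, and the non-allylic C1=C10 alkene is not epoxidised.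

Step 10
Reactants: 21 methyl (1S,5S,6R,8aR)-5-{2-[(2R,3R)-3-(hydroxymethyl)-2-methyloxiran-2-yl]ethyl}-1,5,6-trimethyl-1,2,3,5,6,7,8,8a-octahydronaphthalene-1-carboxylate
Product: 22 methyl (1S,5S,6R,8aR)-1,5,6-trimethyl-5-[(3S,4R)-3,4,5-trihydroxy-3-methylpentyl]-1,2,3,5,6,7,8,8a-octahydronaphthalene-1-carboxylate
Conditions: HClO4 (cat.), THF/H2O 3:1, 0 °C to rt
Reagents that add atoms: water, O
Why: Acid-catalysed epoxide hydrolysis, in which water opens the protonated epoxide at the tertiary carbon C13 with inversion, so that C13 becomes S while C14 keeps its R configuration.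

Step 11
Reactants: 22 methyl (1S,5S,6R,8aR)-1,5,6-trimethyl-5-[(3S,4R)-3,4,5-trihydroxy-3-methylpentyl]-1,2,3,5,6,7,8,8a-octahydronaphthalene-1-carboxylate
Product: 23 methyl (1S,5S,6R,8aR)-5-[(3S,4R)-5-(tert-butyldimethylsilyloxy)-3,4-dihydroxy-3-methylpentyl]-1,5,6-trimethyl-1,2,3,5,6,7,8,8a-octahydronaphthalene-1-carboxylate
Conditions: TBSCl (1.1 equiv), imidazole, CH2Cl2, 0 °C
Reagents that add atoms: tert-butyldimethylsilyl chloride, CC(C)(C)[Si](C)(C)Cl
Why: Selective silyl ether formation at the primary C15 hydroxyl relies on the large rate difference between primary, secondary and tertiary alcohols towards TBSCl/imidazole.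

Step 12
Reactants: 23 methyl (1S,5S,6R,8aR)-5-[(3S,4R)-5-(tert-butyldimethylsilyloxy)-3,4-dihydroxy-3-methylpentyl]-1,5,6-trimethyl-1,2,3,5,6,7,8,8a-octahydronaphthalene-1-carboxylate
Product: 24 methyl (1S,5S,6R,8aR)-5-[(3S,4R)-4-acetoxy-5-(tert-butyldimethylsilyloxy)-3-hydroxy-3-methylpentyl]-1,5,6-trimethyl-1,2,3,5,6,7,8,8a-octahydronaphthalene-1-carboxylate
Conditions: Ac2O (1.5 equiv), pyridine, 4-(dimethylamino)pyridine (cat.), CH2Cl2, 0 °C to rt
Reagents that add atoms: acetic anhydride, CC(=O)OC(C)=O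
Why: Nucleophile-catalysed acylation esterifies the only secondary hydroxyl (C14), the tertiary C13 hydroxyl being too hindered to react under these conditions.

Step 13
Reactants: 24 methyl (1S,5S,6R,8aR)-5-[(3S,4R)-4-acetoxy-5-(tert-butyldimethylsilyloxy)-3-hydroxy-3-methylpentyl]-1,5,6-trimethyl-1,2,3,5,6,7,8,8a-octahydronaphthalene-1-carboxylate
Product: 25 methyl (1S,5S,6R,8aR)-5-[(3S,4R)-4-acetoxy-3,5-dihydroxy-3-methylpentyl]-1,5,6-trimethyl-1,2,3,5,6,7,8,8a-octahydronaphthalene-1-carboxylate
Conditions: HF·pyridine, pyridine, THF, 0 °C to rt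
Reagents that add atoms: none
Why: Fluoride-mediated desilylation under buffered, mildly acidic conditions should free the C15 hydroxyl while keeping acetyl migration from O14 to O15 and ester cleavage slow.

**Compound list**

1 | 2-methylcyclohex-2-en-1-one | CC1=CCCCC1=O | starting material
2 | trimethylaluminium | C[Al](C)C | starting material
3 | allyl iodide | C=CCI | starting material
4 | dimethylaluminium (3R)-2,3-dimethylcyclohex-1-en-1-olate | C[Al](C)OC1=C(C)[C@H](C)CCC1 | intermediate (not isolated)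
5 | lithium [(3R)-2,3-dimethylcyclohex-1-en-1-olato]trimethylaluminate | [Li+].C[Al-](C)(C)OC1=C(C)[C@H](C)CCC1 | intermediate (not isolated)
6 | (2S,3R)-2-allyl-2,3-dimethylcyclohexan-1-one | O=C1CCC[C@@H](C)[C@]1(C)CC=C | intermediate
7 | potassium (5R,6S)-6-allyl-5,6-dimethylcyclohex-1-en-1-olate | [K+].[O-]C1=CCC[C@@H](C)[C@]1(C)CC=C | intermediate (not isolated)
8 | (5R,6S)-6-allyl-5,6-dimethylcyclohex-1-en-1-yl trifluoromethanesulfonate | O=S(=O)(OC1=CCC[C@@H](C)[C@]1(C)CC=C)C(F)(F)F | intermediate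
9 | tributyl(vinyl)stannane | C=C[Sn](CCCC)(CCCC)CCCC | starting material
10 | (5R,6S)-6-allyl-5,6-dimethyl-1-vinylcyclohex-1-ene | C=CC1=CCC[C@@H](C)[C@]1(C)CC=C | intermediate
11 | methyl methacrylate | C=C(C)C(=O)OC | starting material
12 | methyl (1S,5S,6R,8aR)-5-allyl-1,5,6-trimethyl-1,2,3,5,6,7,8,8a-octahydronaphthalene-1-carboxylate | COC(=O)[C@@]1(C)CCC=C2[C@H]1CC[C@@H](C)[C@]2(C)CC=C | intermediate
13 | methyl (1S,5S,6R,8aR)-5-[3-(9-borabicyclo[3.3.1]nonan-9-yl)propyl]-1,5,6-trimethyl-1,2,3,5,6,7,8,8a-octahydronaphthalene-1-carboxylate | COC(=O)[C@@]1(C)CCC=C2[C@H]1CC[C@@H](C)[C@]2(C)CCCB3C4CCCC3CCC4 | intermediate (not isolated)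
14 | methyl (1S,5S,6R,8aR)-5-(3-hydroxypropyl)-1,5,6-trimethyl-1,2,3,5,6,7,8,8a-octahydronaphthalene-1-carboxylate | COC(=O)[C@@]1(C)CCC=C2[C@H]1CC[C@@H](C)[C@]2(C)CCCO | intermediate
15 | methyl (1S,5S,6R,8aR)-1,5,6-trimethyl-5-(3-oxopropyl)-1,2,3,5,6,7,8,8a-octahydronaphthalene-1-carboxylate | COC(=O)[C@@]1(C)CCC=C2[C@H]1CC[C@@H](C)[C@]2(C)CCC=O | intermediate
16 | dimethyl (1-diazo-2-oxopropyl)phosphonate (Ohira–Bestmann reagent) | COP(=O)(OC)C(=[N+]=[N-])C(C)=O | starting material
17 | methyl (1S,5S,6R,8aR)-5-(but-3-yn-1-yl)-1,5,6-trimethyl-1,2,3,5,6,7,8,8a-octahydronaphthalene-1-carboxylate | COC(=O)[C@@]1(C)CCC=C2[C@H]1CC[C@@H](C)[C@]2(C)CCC#C | intermediate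
18 | paraformaldehyde (formaldehyde source) | C=O | starting material
19 | methyl (1S,5S,6R,8aR)-5-[(3E)-4-(dimethylalumanyl)-3-methylbut-3-en-1-yl]-1,5,6-trimethyl-1,2,3,5,6,7,8,8a-octahydronaphthalene-1-carboxylate | COC(=O)[C@@]1(C)CCC=C2[C@H]1CC[C@@H](C)[C@]2(C)CC/C(C)=C/[Al](C)C | intermediate (not isolated)
20 | methyl (1S,5S,6R,8aR)-5-[(3E)-5-hydroxy-3-methylpent-3-en-1-yl]-1,5,6-trimethyl-1,2,3,5,6,7,8,8a-octahydronaphthalene-1-carboxylate | COC(=O)[C@@]1(C)CCC=C2[C@H]1CC[C@@H](C)[C@]2(C)CC/C(C)=C/CO | intermediate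
21 | methyl (1S,5S,6R,8aR)-5-{2-[(2R,3R)-3-(hydroxymethyl)-2-methyloxiran-2-yl]ethyl}-1,5,6-trimethyl-1,2,3,5,6,7,8,8a-octahydronaphthalene-1-carboxylate | COC(=O)[C@@]1(C)CCC=C2[C@H]1CC[C@@H](C)[C@]2(C)CC[C@@]3(C)O[C@@H]3CO | intermediate
22 | methyl (1S,5S,6R,8aR)-1,5,6-trimethyl-5-[(3S,4R)-3,4,5-trihydroxy-3-methylpentyl]-1,2,3,5,6,7,8,8a-octahydronaphthalene-1-carboxylate | COC(=O)[C@@]1(C)CCC=C2[C@H]1CC[C@@H](C)[C@]2(C)CC[C@](C)(O)[C@@H](CO)O | intermediate
23 | methyl (1S,5S,6R,8aR)-5-[(3S,4R)-5-(tert-butyldimethylsilyloxy)-3,4-dihydroxy-3-methylpentyl]-1,5,6-trimethyl-1,2,3,5,6,7,8,8a-octahydronaphthalene-1-carboxylate | COC(=O)[C@@]1(C)CCC=C2[C@H]1CC[C@@H](C)[C@]2(C)CC[C@](C)(O)[C@@H](CO[Si](C)(C)C(C)(C)C)O | intermediate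
24 | methyl (1S,5S,6R,8aR)-5-[(3S,4R)-4-acetoxy-5-(tert-butyldimethylsilyloxy)-3-hydroxy-3-methylpentyl]-1,5,6-trimethyl-1,2,3,5,6,7,8,8a-octahydronaphthalene-1-carboxylate | COC(=O)[C@@]1(C)CCC=C2[C@H]1CC[C@@H](C)[C@]2(C)CC[C@](C)(O)[C@@H](CO[Si](C)(C)C(C)(C)C)OC(C)=O | intermediate
25 | methyl (1S,5S,6R,8aR)-5-[(3S,4R)-4-acetoxy-3,5-dihydroxy-3-methylpentyl]-1,5,6-trimethyl-1,2,3,5,6,7,8,8a-octahydronaphthalene-1-carboxylate | COC(=O)[C@@]1(C)CCC=C2[C@H]1CC[C@@H](C)[C@]2(C)CC[C@](C)(O)[C@@H](CO)OC(C)=O | target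

**Step count and risks**

Total step count: 13. Longest linear sequence: 13 steps (1 to 25).

Steps most likely to fail:

Step 4. The cycloaddition must meet three demands at once, and any of them may slip: bonding of the methacrylate α-carbon to C2 instead of C5, approach from the face of the C9 methyl, or exo placement of the ester. The acid-sensitive diene may also oligomerise before the sluggish 1,1-disubstituted dienophile reacts. The fallback sets out from diene 10 and uses the more reactive aldehyde dienophile at low temperature: methacrolein with BF3·OEt2 in CH2Cl2 at −78 °C should give (1S,5S,6R,8aR)-5-allyl-1,5,6-trimethyl-1,2,3,5,6,7,8,8a-octahydronaphthalene-1-carbaldehyde F1. Pinnick oxidation (NaClO2, NaH2PO4, 2-methylbut-2-ene, t-BuOH/H2O) then gives (1S,5S,6R,8aR)-5-allyl-1,5,6-trimethyl-1,2,3,5,6,7,8,8a-octahydronaphthalene-1-carboxylic acid F2, and methylation with Me3SiCHN2 in toluene/MeOH returns to ester 12.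

Step 10. Opening of the protonated epoxide may proceed with too much carbocation character at C13. That would erode the inversion, allow a hydride shift to a ketone, or let the C1=C10 alkene capture the cation in a ring-forming side reaction. The fallback sets out from epoxy alcohol 21 and delivers the oxygen intramolecularly. Boc2O with 1-methylimidazole in toluene gives methyl (1S,5S,6R,8aR)-5-{2-[(2R,3R)-3-(tert-butoxycarbonyloxymethyl)-2-methyloxiran-2-yl]ethyl}-1,5,6-trimethyl-1,2,3,5,6,7,8,8a-octahydronaphthalene-1-carboxylate F3. With BF3·OEt2 in CH2Cl2 at −40 °C the carbonate carbonyl oxygen should attack C13 from the back with loss of isobutene and give methyl (1S,5S,6R,8aR)-5-{2-[(4S,5R)-5-hydroxy-4-methyl-2-oxo-1,3-dioxan-4-yl]ethyl}-1,5,6-trimethyl-1,2,3,5,6,7,8,8a-octahydronaphthalene-1-carboxylate F4. Methanolysis with K2CO3 in MeOH returns to triol 22.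

Step 8. Transfer of the alkenyl group from aluminium to formaldehyde may be slow, so that protonolysis on work-up or methyl transfer competes, and prolonged exposure to AlMe3 may begin to attack the ester. The fallback sets out from alkyne 17, runs the same carboalumination to alkenylalane 19 and quenches it with I2 in THF at −30 °C, a fast and clean trapping. This gives methyl (1S,5S,6R,8aR)-5-[(3E)-4-iodo-3-methylbut-3-en-1-yl]-1,5,6-trimethyl-1,2,3,5,6,7,8,8a-octahydronaphthalene-1-carboxylate F5. Stille hydroxymethylation with (tributylstannyl)methanol and Pd(PPh3)4 in dioxane at 80 °C then forms the C14–C15 bond and returns to allylic alcohol 20.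

**Further compounds**

F1 | step 4 | (1S,5S,6R,8aR)-5-allyl-1,5,6-trimethyl-1,2,3,5,6,7,8,8a-octahydronaphthalene-1-carbaldehyde | O=C[C@@]1(C)CCC=C2[C@H]1CC[C@@H](C)[C@]2(C)CC=C
F2 | step 4 | (1S,5S,6R,8aR)-5-allyl-1,5,6-trimethyl-1,2,3,5,6,7,8,8a-octahydronaphthalene-1-carboxylic acid | OC(=O)[C@@]1(C)CCC=C2[C@H]1CC[C@@H](C)[C@]2(C)CC=C
F3 | step 10 | methyl (1S,5S,6R,8aR)-5-{2-[(2R,3R)-3-(tert-butoxycarbonyloxymethyl)-2-methyloxiran-2-yl]ethyl}-1,5,6-trimethyl-1,2,3,5,6,7,8,8a-octahydronaphthalene-1-carboxylate | COC(=O)[C@@]1(C)CCC=C2[C@H]1CC[C@@H](C)[C@]2(C)CC[C@@]3(C)O[C@@H]3COC(=O)OC(C)(C)C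
F4 | step 10 | methyl (1S,5S,6R,8aR)-5-{2-[(4S,5R)-5-hydroxy-4-methyl-2-oxo-1,3-dioxan-4-yl]ethyl}-1,5,6-trimethyl-1,2,3,5,6,7,8,8a-octahydronaphthalene-1-carboxylate | COC(=O)[C@@]1(C)CCC=C2[C@H]1CC[C@@H](C)[C@]2(C)CC[C@]3(C)OC(=O)OC[C@H]3O
F5 | step 8 | methyl (1S,5S,6R,8aR)-5-[(3E)-4-iodo-3-methylbut-3-en-1-yl]-1,5,6-trimethyl-1,2,3,5,6,7,8,8a-octahydronaphthalene-1-carboxylate | COC(=O)[C@@]1(C)CCC=C2[C@H]1CC[C@@H](C)[C@]2(C)CC/C(C)=C/I
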